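The numbers of this flask were chosen freely; the result is computed.

The amounts came first: Z at 4.75 mM plus J at 0.250 mM makes 5.00 mM, level with L at 5.0 mM, so L can serve both.

| flask | L | Z | J | temperature | time |
|---|---|---|---|---|---|
| zeta | 5.0 mM | 4.75 mM | 0.250 mM | 40 °C | 2.0 min |
| alpha | 5.0 mM | 4.75 mM | 0.250 mM | 30 °C | 2.0 min |
| theta | 5.0 mM | 4.75 mM | 0.250 mM | 20 °C | 2.0 min |

    L + Z → L.Z (k1 = 26 L mol⁻¹ s⁻¹, Ea1 = 42.0 kJ mol⁻¹)
    L + Z → X, rate k2*[L] as long as [Z] is above zero (k2 = 0.20 s⁻¹, Ea2 = 69.0 kJ mol⁻¹)
    L + J → L.J (k3 = 230 L mol⁻¹ s⁻¹, Ea3 = 44.0 kJ mol⁻¹)
    (constants at 20 °C)

* which of these there is most of at the end, counted by the L in it, zeta (L / L.Z / X)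
* which of these there is most of at the end, counted by the L in it, alpha (L / L.Z / X)
* which of these there is most of at the end, counted by the L in it, theta (L / L.Z / X)
* how much there is at the end of the one of these that leads, in percent of the L charged: zeta
* how much there is at the end of the one of these that leads, in percent of the L charged: alpha
* how much there is at the end of the one of these that leads, in percent of the L charged: theta

- at 20 °C the constants are as listed, elsewhere as the activation energies make them

But two steps compete for each Z. I divided the ring rate by the link rate, and L cancelled. That left c×/[Z], where c× is the crossing concentration, the ring constant over the link constant (the usual effective molarity): the [Z] at which ring closure and linking run level. Ring closure has the higher activation energy, so c× climbs with temperature: 7.69 mM in theta, 11.1 mM in alpha, 15.6 mM in zeta. Even in theta c× stands above the charged Z, and [Z] can only fall, so I expected ring closure to outrun linking from the start.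

Next came the time. In theta, L stays at least level with Z, so ring closure alone halves Z in no longer than 3.47 s, far short of 2.0 min. So I counted on the whole charge of Z reacting in theta, and in the warmer alpha and zeta too, where the ring constant is larger. Each Z spent goes to X with share c×/(c× + [Z]). Summed over the charge, X = c× ln((c× + Z charged)/c×), and the charge of L does not enter. That gave X at 82.9% of the L charged in zeta, 79.1% in alpha and 74.0% in theta.

The forecast named X in each flask, at 82.9% in zeta, 79.1% in alpha and 74% in theta, holding that “the outcome is set only by the competition between first-order ring closure and second-order linking”. My figures were the same.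

The simulation gave X leading at 82.9% in zeta, 79.1% in alpha and 74.0% in theta, so one logarithm per flask was the cheap road. In zeta, ring closure used Z at 3.3 times the rate of linking at the start and at 7.0 times at 0.00828 min, a ratio that through c× puts [Z] near 2.22 mM at that moment. For the neighbour of zeta charged with 1.9 mM of Z, the same c× gave X at 35.9% of the L charged. The simulation gave 35.9%, with L leading at 57.0%.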